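Numbering used below: C1 is the carbinol carbon bearing CH2OBz (C7), C2 is CHOBz, C3 is CHOH, C4=C5 is the alkene and C6 is CHCl. The β face carries 1-OH and 2-OBz. The α face carries 3-OH, 6-Cl and C7. The target is (1R,2R,5S,6R) by IUPAC numbering.

**Retrosynthetic overview**
1. 12 ⇒ diene 10 by anti addition of Cl (C6, α) and O (C1, β) across C1=C6. A chloriranium/acyloxonium pair replaces the plant's oxirane-then-chloride sequence, and the 2β-benzoate places the new oxygen cis to itself.
2. 10 ⇒ 8, an arene 2,3-oxide masked as its HBr adduct. Benzoate opens the C2–C3 oxirane at allylic C2 (arene oxide → trans-dihydrodiol ester logic), and loss of HBr then unveils the diene. The mask blocks racemisation through the oxepine.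
3. 8 ⇒ 5 ⇒ 4 ⇒ 3. The oxirane comes from a hydroxyl-directed, desymmetrising epoxidation of the Cs-symmetric dihydroarene 3, which is the only source of absolute configuration. 3 ⇒ cyclohexa-1,4-diene + CH2O.
4. Ring order: the carbocycle is bought. The C2–C3 oxirane forms in step 2. The C1–C6 onium ring and the C1/C2 dioxolanylium ring form in step 7 and are opened in the same flask.

Assumption: the ligand antipode that gives 4 rather than ent-4 is fixed by one test run. Both antipodes come from commercial (R,R)- or (S,S)-cyclohexane-1,2-diamine.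

**Step 1**
Reactants: 1 cyclohexa-1,4-diene
Product: 3 (cyclohexa-2,5-dien-1-yl)methanol, via cyclohexadienyllithium 2 (not isolated)
Conditions: s-BuLi, TMEDA, THF, −78 °C; CH2O gas from dry paraformaldehyde, −78 → 0 °C; H2O
Reagents that add atoms: paraformaldehyde, reacting as formaldehyde, C=O
Why: Deprotonation of the doubly allylic CH2 gives a pentadienyl-type anion that adds to the aldehyde through its central carbon (carbanion addition to a carbonyl), so the unconjugated Cs-symmetric diene is kept and no stereocentre is formed.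

**Step 2**
Reactants: 3 (cyclohexa-2,5-dien-1-yl)methanol
Product: 4 [(1R,2S,6S)-7-oxabicyclo[4.1.0]hept-3-en-2-yl]methanol (oxirane on the α face and cis to CH2OH)
Conditions: VO(OiPr)3 (2 mol %), C2-symmetric bis-hydroxamic acid ligand from trans-cyclohexane-1,2-diamine (4 mol %), cumene hydroperoxide (1.1 equiv), toluene, 0 °C
Reagents that add atoms: cumene hydroperoxide, CC(C)(OO)c1ccccc1
Why: In this vanadium/bis-hydroxamic acid desymmetrising epoxidation of a homoallylic alcohol the metal-bound alkoxide delivers oxygen to the face syn to CH2OH, the ligand picks one of the two enantiotopic C=C bonds (setting C1, C2 and C3 together), and the minor enantiomer is consumed faster by a second epoxidation, which raises the ee.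

**Step 3**
Reactants: 4 epoxy alcohol
Product: 5 [(1R,2S,6S)-7-oxabicyclo[4.1.0]hept-3-en-2-yl]methyl benzoate
Conditions: BzCl (1.1 equiv), pyridine, CH2Cl2, 0 °C
Reagents that add atoms: benzoyl chloride, O=C(Cl)c1ccccc1
Why: Plain O-acylation of the primary alcohol touches no stereocentre, installs the C7 benzoate of the target, and removes a free OH that would otherwise cyclise onto the seleniranium ion of step 4.

**Step 4**
Reactants: 5 epoxy benzoate
Product: 8 [(1R,4R,6S)-4-bromo-7-oxabicyclo[4.1.0]hept-2-en-2-yl]methyl benzoate, via selenobromide adduct 6 (not isolated), via selenoxide 7 (not isolated)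
Conditions: PhSeBr (1.05 equiv), CH2Cl2, −78 °C; then pyridine, 30 % H2O2 (2.2 equiv), 0 °C → rt
Reagents that add atoms: phenylselanyl bromide, Br[Se]c1ccccc1
Why: In this anti selenobromination followed by selenoxide syn elimination PhSe+ takes the free β face, bromide opens the seleniranium ion at the less hindered C5 from the α face (setting 5α-Br), and the selenoxide eliminates away from the C–Br carbon through the syn 1β-H, which moves the alkene to C1=C6 and makes C2 the only allylic oxirane carbon.

**Step 5**
Reactants: 8 bromo vinyl oxirane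
Product: 9 [(3R,5S,6S)-6-(benzoyloxy)-3-bromo-5-hydroxycyclohex-1-en-1-yl]methyl benzoate
Conditions: PhCO2H (2 equiv), CH2Cl2, 0 °C → rt; NaHCO3 wash
Reagents that add atoms: benzoic acid, O=C(O)c1ccccc1
Why: In this acid-promoted SN2-type opening of a vinyl oxirane benzoate (directly or relayed by the C7 benzoate) enters at allylic C2 from the β face with inversion while the C3–O bond is kept, giving the trans 2β-benzoate/3α-alcohol with the ester already on the correct oxygen.

**Step 6**
Reactants: 9 bromo hydroxy dibenzoate
Product: 10 [(5S,6S)-6-(benzoyloxy)-5-hydroxycyclohexa-1,3-dien-1-yl]methyl benzoate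
Conditions: DBU (1.5 equiv), toluene, 0 °C → rt
Reagents that add atoms: none
Why: In this E2 dehydrobromination the pseudo-axial 5α-Br is anti-periplanar to 4β-H, so the conjugated diene forms and the auxiliary C5 centre disappears, while C2 and C3 stay fixed because no oxirane remains that could tautomerise to an oxepine.

**Step 7**
Reactants: 10 diene hydroxy dibenzoate
Product: 12 [(1R,2R,5S,6R)-6-(benzoyloxy)-2-chloro-1,5-dihydroxycyclohex-3-en-1-yl]methyl benzoate, via dioxolanylium ion 11 (not isolated)
Conditions: NCS (1.05 equiv), thiourea (5 mol %), acetone–H2O 5:1, 0 °C, dark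
Reagents that add atoms: N-chlorosuccinimide, O=C1CCC(=O)N1Cl; water, O
Why: Proposed new method: activated NCS should deliver Cl+ to the more nucleophilic trisubstituted C1=C6 bond from the α face, anti to the pseudo-axial 2β-benzoate (the site and face I expect peracids to prefer in such diene esters), while the carbonyl oxygen of that benzoate (or the C7 benzoate, or water, all converging on the same product) closes on tertiary C1 from the β face, so Cl ends 6α and O ends 1β, and hydrolysis of 11 leaves the ester on the secondary O-2 because any tertiary ester migrates there; the closest known chemistry is halohydrin formation with neighbouring-ester participation (Woodward–Prévost cis-hydroxylation, halocyclisation of allylic benzoates).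

**Compound list**
1 | cyclohexa-1,4-diene | C1C=CCC=C1 | starting material
2 | cyclohexa-2,5-dien-1-yllithium | [Li]C1C=CCC=C1 | intermediate
3 | (cyclohexa-2,5-dien-1-yl)methanol | OCC1C=CCC=C1 | intermediate
4 | [(1R,2S,6S)-7-oxabicyclo[4.1.0]hept-3-en-2-yl]methanol | OC[C@@H]1C=CC[C@@H]2O[C@H]12 | intermediate
5 | [(1R,2S,6S)-7-oxabicyclo[4.1.0]hept-3-en-2-yl]methyl benzoate | O=C(OC[C@@H]1C=CC[C@@H]2O[C@H]12)c1ccccc1 | intermediate
6 | [(1R,2S,3R,4R,6S)-4-bromo-3-(phenylselanyl)-7-oxabicyclo[4.1.0]heptan-2-yl]methyl benzoate | O=C(OC[C@@H]1[C@@H]([Se]c2ccccc2)[C@H](Br)C[C@@H]3O[C@H]13)c1ccccc1 | intermediate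
7 | selenoxide of 6 (Se configuration undefined) | O=C(OC[C@@H]1[C@@H]([Se](=O)c2ccccc2)[C@H](Br)C[C@@H]3O[C@H]13)c1ccccc1 | intermediate
8 | [(1R,4R,6S)-4-bromo-7-oxabicyclo[4.1.0]hept-2-en-2-yl]methyl benzoate | O=C(OCC1=C[C@H](Br)C[C@@H]2O[C@H]12)c1ccccc1 | intermediate
9 | [(3R,5S,6S)-6-(benzoyloxy)-3-bromo-5-hydroxycyclohex-1-en-1-yl]methyl benzoate | O=C(OCC1=C[C@H](Br)C[C@H](O)[C@H]1OC(=O)c1ccccc1)c1ccccc1 | intermediate
10 | [(5S,6S)-6-(benzoyloxy)-5-hydroxycyclohexa-1,3-dien-1-yl]methyl benzoate | O=C(OCC1=CC=C[C@H](O)[C@H]1OC(=O)c1ccccc1)c1ccccc1 | intermediate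
11 | cis-fused 2-phenyl-1,3-dioxolan-2-ylium ion bridging O-1 and O-2 (6α-Cl, 3α-OH) | O=C(OC[C@@]12OC(c3ccccc3)=[O+][C@@H]1[C@@H](O)C=C[C@H]2Cl)c1ccccc1 | intermediate
12 | [(1R,2R,5S,6R)-6-(benzoyloxy)-2-chloro-1,5-dihydroxycyclohex-3-en-1-yl]methyl benzoate | O=C(OC[C@]1(O)[C@H](Cl)C=C[C@H](O)[C@H]1OC(=O)c1ccccc1)c1ccccc1 | target

Total step count: 7. Longest linear sequence: 7.

**Steps most likely to fail**

Step 7 carries the most risk. Cl+ may attack the diene terminus C4 and give 1,4-adducts, or the allylic alcohol may be oxidised and the ring aromatise. The fallback sets out from 10 and returns at 12. It builds the oxirane under reagent control and brings chloride in afterwards. Shi epoxidation (the fructose-derived ketone antipode that attacks the β face, Oxone, K2CO3 buffer, MeCN–dimethoxymethane–H2O, 0 °C) gives the 1β,6β-epoxide [(1S,2R,3S,6S)-2-(benzoyloxy)-3-hydroxy-7-oxabicyclo[4.1.0]hept-4-en-1-yl]methyl benzoate F1. Pyridinium chloride in CH2Cl2 then opens it at allylic C6 with inversion to give 12.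

Step 4 is second. Bromide may open the seleniranium ion at C6 instead of C5, which would move the alkene to C4=C5 and reverse the regiochemistry of step 5. The fallback sets out from 5 and returns at 8. It uses a Schenck ene reaction in place of selenium. Singlet oxygen (O2, tetraphenylporphyrin, visible light, CH2Cl2, −20 °C) approaches the free β face and abstracts the 1β-H next to the larger allylic substituent. This gives the allylic hydroperoxide [(1R,4S,6S)-4-hydroperoxy-7-oxabicyclo[4.1.0]hept-2-en-2-yl]methyl benzoate F2. PPh3 in the same flask reduces it to the allylic alcohol [(1R,4S,6S)-4-hydroxy-7-oxabicyclo[4.1.0]hept-2-en-2-yl]methyl benzoate F3. Appel bromination (CBr4, PPh3, CH2Cl2, 0 °C) with inversion gives 8.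

Step 2 is third. The ee on this cyclic primary homoallylic alcohol is untested, and the doubly allylic C–H bonds invite aromatisation. The fallback sets out from 3 and returns at 4. It replaces asymmetric catalysis with resolution. Achiral directed epoxidation (VO(acac)2, t-BuOOH, CH2Cl2, 0 °C) gives the racemic cis-epoxy alcohol F4. A lipase kinetic resolution (lipase from a commercial panel, vinyl acetate, MTBE, enzyme and acyl donor chosen so that the unwanted antipode reacts) acetylates it to [(1S,2R,6R)-7-oxabicyclo[4.1.0]hept-3-en-2-yl]methyl acetate F5. This leaves 4, at most 50 %, to be separated by chromatography.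

**Further compounds**
F1 | step 7 | [(1S,2R,3S,6S)-2-(benzoyloxy)-3-hydroxy-7-oxabicyclo[4.1.0]hept-4-en-1-yl]methyl benzoate | O=C(OC[C@]12O[C@H]1C=C[C@H](O)[C@H]2OC(=O)c1ccccc1)c1ccccc1
F2 | step 4 | [(1R,4S,6S)-4-hydroperoxy-7-oxabicyclo[4.1.0]hept-2-en-2-yl]methyl benzoate | O=C(OCC1=C[C@@H](OO)C[C@@H]2O[C@H]12)c1ccccc1
F3 | step 4 | [(1R,4S,6S)-4-hydroxy-7-oxabicyclo[4.1.0]hept-2-en-2-yl]methyl benzoate | O=C(OCC1=C[C@@H](O)C[C@@H]2O[C@H]12)c1ccccc1
F4 | step 2 | racemic cis-(7-oxabicyclo[4.1.0]hept-3-en-2-yl)methanol (both enantiomers) | OC[C@@H]1C=CC[C@@H]2O[C@H]12.OC[C@H]1C=CC[C@H]2O[C@@H]12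
F5 | step 2 | [(1S,2R,6R)-7-oxabicyclo[4.1.0]hept-3-en-2-yl]methyl acetate | CC(=O)OC[C@H]1C=CC[C@H]2O[C@@H]12
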